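**Plan**
- Retrosynthetic cuts: the cinnamate ester C–O bond; the sp2–sp3 bond between ring carbon C6 and the side chain; the bonds C5–C6 and C6–C7 of the oxepene (ring atoms O1, C2, C3, C4, C5=C6, C7), which takes C6 out and contracts the ring to a 3,4-dihydro-2H-pyran; the enol ether back to a lactol and a terminal alkene; last the aldol bond between C2 and the CH2 next to the aryl ketone.
- Enabling feature: C6 is a single sp2 carbon between C5 and the oxygen-bound C7, so it can be delivered as dibromocarbene to the enol ether of the six-membered ring that already carries C2; opening of the cyclopropane enlarges the ring and leaves bromine on C6 as the coupling handle.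
- Forward order: aryl enol silane plus tert-butyl 2-oxohept-6-enoate (aldol); alkene cleavage to the lactol and dehydration (six-membered ring); carbene ring expansion (seven-membered ring); acetal reduction; Negishi coupling of the side chain; cinnamate esterification; removal of the tert-butyl ester and silyl ethers.
- Stereochemistry: C2 (S), the only stereocentre, comes from a copper bis(oxazoline)-catalysed Mukaiyama aldol and is not touched afterwards; the E side-chain olefin comes from SeO2 oxidation of the trans methyl group of 5-bromo-2-methylpent-2-ene; the E cinnamate comes from p-coumaric acid; the ring olefin is cis because it is formed inside a ring.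

Key step: step 8

Abbreviations: Ar = 2,5-bis(tert-butyldimethylsilyloxy)phenyl; TBS = tert-butyldimethylsilyl; TES = triethylsilyl; TMS = trimethylsilyl; (S,S)-tBu-box = 2,2'-(propane-2,2-diyl)bis[(4S)-4-tert-butyl-4,5-dihydro-1,3-oxazole].

Assumption: the (S,S)-tBu-box complex of divalent copper is taken to direct the enol silane to the si face of the chelated α-keto ester, as it does with pyruvate esters; this face gives the (S) carbinol the target needs.

Step 1
Reactants: 1 2',5'-dihydroxyacetophenone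
Product: 2 1-Ar-ethan-1-one [2',5'-bis(tert-butyldimethylsilyloxy)acetophenone]
Conditions: TBSCl, imidazole, DMF, 40 °C
Reagents that add atoms: tert-butyldimethylsilyl chloride, CC(C)(C)[Si](C)(C)Cl
Why: Phenol O-silylation with a silyl chloride and imidazole is standard, gentle warming overcomes the hydrogen bond of the 2'-hydroxyl to the ketone, and the silyl ethers mask the acidic phenols for the enol silane, carbene and organozinc steps.

Step 2
Reactants: 2 1-Ar-ethan-1-one
Product: 3 (1-Ar-ethenyloxy)trimethylsilane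
Conditions: TMSOTf, Et3N, CH2Cl2, 0 °C
Reagents that add atoms: trimethylsilyl trifluoromethanesulfonate, C[Si](C)(C)OS(=O)(=O)C(F)(F)F
Why: Soft enolisation of the methyl ketone (silyl enol ether formation) gives the only possible enol silane without a free enolate, so the ortho silyl group has no chance to migrate.

Step 3
Reactants: 4 5-bromopent-1-ene; 5 di-tert-butyl oxalate
Product: 7 tert-butyl 2-oxohept-6-enoate, via pent-4-enylmagnesium bromide 6 (not isolated)
Conditions: Mg, THF, rt; then 5 (1.5 equiv), THF, −78 °C; 1 M HCl quench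
Reagents that add atoms: none
Why: Grignard formation and acyl substitution on a dialkyl oxalate at −78 °C stop at the α-keto ester because the magnesium hemiketal alkoxide survives until the acidic quench and the excess of oxalate suppresses double addition.

Step 4
Reactants: 3 (1-Ar-ethenyloxy)trimethylsilane; 7 tert-butyl 2-oxohept-6-enoate
Product: 9 tert-butyl (2S)-2-(2-Ar-2-oxoethyl)-2-hydroxyhept-6-enoate, via trimethylsilyl ether 8 (not isolated)
Conditions: Cu(OTf)2 (10 mol %), (S,S)-tBu-box (11 mol %), THF, −78 to −40 °C; then 1 M HCl, THF, 0 °C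
Reagents that add atoms: none
Why: In this catalytic enantioselective Mukaiyama aldol addition the α-keto ester chelates divalent copper in the square plane of the bis(oxazoline) complex, a tert-butyl group of the ligand screens the re face of the keto carbonyl and the enol silane adds to the si face to set C2 as (S), after which dilute acid removes the transferred TMS group.

Step 5
Reactants: 9 tert-butyl (2S)-2-(2-Ar-2-oxoethyl)-2-hydroxyhept-6-enoate
Product: 12 tert-butyl (2S)-2-(2-Ar-2-oxoethyl)-6-hydroxyoxane-2-carboxylate, via triol 10 (not isolated), via hydroxy aldehyde 11 (not isolated)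
Conditions: OsO4 (2 mol %), NaIO4, 2,6-lutidine, dioxane/H2O 3:1, rt
Reagents that add atoms: osmium tetroxide, O=[Os](=O)(=O)=O (delivers the oxygen); sodium periodate, [Na+].[O-]I(=O)(=O)=O (terminal oxidant)
Why: In this Lemieux–Johnson oxidation OsO4 dihydroxylates only the terminal alkene, periodate cleaves the diol and the tertiary hydroxyl closes the resulting 6-oxo chain to the six-membered lactol, while the lutidine buffer keeps the β-hydroxy ketone from retro-aldol cleavage.

Step 6
Reactants: 12 tert-butyl (2S)-2-(2-Ar-2-oxoethyl)-6-hydroxyoxane-2-carboxylate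
Product: 14 tert-butyl (2S)-2-(2-Ar-2-oxoethyl)-3,4-dihydro-2H-pyran-2-carboxylate, via anomeric mesylate 13 (not isolated)
Conditions: MsCl, Et3N, CH2Cl2, 0 °C to reflux
Reagents that add atoms: none
Why: Lactol dehydration through the anomeric sulfonate (mesylation, then amine-mediated elimination across C5–C6) is a standard entry to cyclic enol ethers, and the quaternary C2 has no hydrogen and takes no part.

Step 7
Reactants: 15 phenylmercury chloride; 16 bromoform
Product: 17 phenyl(tribromomethyl)mercury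
Conditions: KOtBu, benzene, 5 °C
Reagents that add atoms: none
Why: Tribromomethyl anion made from bromoform and tert-butoxide displaces chloride at mercury (organomercurial formation by anion capture) to give a neutral, storable dibromocarbene transfer reagent, so the key step needs no base.

Step 8
Reactants: 14 tert-butyl (2S)-2-(2-Ar-2-oxoethyl)-3,4-dihydro-2H-pyran-2-carboxylate; 17 phenyl(tribromomethyl)mercury
Product: 19 tert-butyl (2S)-2-(2-Ar-2-oxoethyl)-6-bromo-7-methoxy-2,3,4,7-tetrahydrooxepine-2-carboxylate, via dibromocyclopropane 18 (not isolated)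
Conditions: 17 (1.5 equiv), benzene, 80 °C; filter, concentrate; then AgClO4, NaHCO3, MeOH, 0 °C to rt, dark
Reagents that add atoms: methanol, CO
Why: On heating, 17 extrudes PhHgBr and releases dibromocarbene without base, and this electrophilic carbene adds in a concerted [2+1] step to the enol ether of 14 (pyran C5=C6, the only electron-rich alkene present), which closes the three-membered ring and makes both new C–C bonds to the inserted carbon. Silver ion then pulls off the bromide that lies over the six-membered ring while the shared C–C bond of 18 opens in a disrotatory two-electron electrocyclic sense, so the oxepene is formed by enlargement of the pyran and not by a cyclisation, and its ring olefin can only be cis. The ring oxygen stabilises the 2-bromoallyl cation as an oxocarbenium ion, which methanol captures at the oxygen-bound carbon to give the mixed acetal with bromine left on C6. The closest known reactions are the dihalocarbene ring expansions of glycals and 3,4-dihydro-2H-pyrans to 2-halo-oxepine acetals and the silver-assisted methanolysis of gem-dibromobicycloalkanes. The cyclopropane carbons and C7 are formed without control as mixtures, which is harmless because the former become sp2 or acetal carbons on opening and C7 becomes CH2 in step 9, while C2 lies away from the reacting atoms and keeps its (S) configuration. The selectivity needed is regiochemical (which cyclopropane bond breaks, where methanol enters) and is secured by the ring oxygen, which can support positive charge only at C7, and the neutral carbene source with NaHCO3 buffering protects the enolisable β-alkoxy ketone, the tert-butyl ester and the silyl ethers.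

Step 9
Reactants: 19 tert-butyl (2S)-2-(2-Ar-2-oxoethyl)-6-bromo-7-methoxy-2,3,4,7-tetrahydrooxepine-2-carboxylate
Product: 20 tert-butyl (2S)-2-(2-Ar-2-oxoethyl)-6-bromo-2,3,4,7-tetrahydrooxepine-2-carboxylate
Conditions: Et3SiH, BF3·OEt2, CH2Cl2, −78 to −40 °C
Reagents that add atoms: none
Why: In this ionic hydrogenation of an allylic mixed acetal BF3 ionises the C7 methoxy group to the conjugated oxocarbenium ion and triethylsilane delivers hydride to the oxygen-bound carbon, as in silane reductions of 2,3-unsaturated glycosides, which removes the uncontrolled C7 centre at a temperature chosen to spare the tert-butyl ester and the aryl ketone.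

Step 10
Reactants: 21 5-bromo-2-methylpent-2-ene
Product: 22 (2E)-5-bromo-2-methylpent-2-en-1-ol
Conditions: SeO2 (10 mol %), tBuOOH, salicylic acid (10 mol %), CH2Cl2, rt
Reagents that add atoms: tert-butyl hydroperoxide, CC(C)(C)OO (oxygen source); selenium dioxide, O=[Se]=O (transfers the oxygen)
Why: Selenium dioxide allylic oxidation (ene reaction, then [2,3]-sigmatropic shift) attacks the methyl group trans to the chain of a gem-dimethyl trisubstituted alkene, so the E allylic alcohol should form and the primary bromide is untouched.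

Step 11
Reactants: 22 (2E)-5-bromo-2-methylpent-2-en-1-ol
Product: 23 [(2E)-5-bromo-2-methylpent-2-en-1-yl]oxy(triethyl)silane
Conditions: TESCl, imidazole, CH2Cl2, 0 °C
Reagents that add atoms: triethylsilyl chloride, CC[Si](CC)(CC)Cl
Why: Silylation of a primary alcohol is standard, and the TES ether tolerates zinc insertion and cross-coupling yet can later be removed by acid mild enough to leave the aryl TBS ethers.

Step 12
Reactants: 20 tert-butyl (2S)-2-(2-Ar-2-oxoethyl)-6-bromo-2,3,4,7-tetrahydrooxepine-2-carboxylate; 23 [(2E)-5-bromo-2-methylpent-2-en-1-yl]oxy(triethyl)silane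
Product: 25 tert-butyl (2S)-2-(2-Ar-2-oxoethyl)-6-[(3E)-4-methyl-5-(triethylsilyloxy)pent-3-en-1-yl]-2,3,4,7-tetrahydrooxepine-2-carboxylate, via alkylzinc bromide 24 (not isolated)
Conditions: 23, Zn dust (activated by BrCH2CH2Br and TMSCl), LiCl, THF, 50 °C; then 20, PdCl2(dppf) (5 mol %), THF, 50 °C
Reagents that add atoms: none
Why: In this Negishi sp3–sp2 coupling zinc inserts into the primary C–Br bond, the alkylzinc bromide tolerates ketone, ester and silyl ethers, and zerovalent palladium bearing the wide-bite-angle dppf ligand couples at the alkenyl bromide faster than β-hydride elimination can occur, so the cis ring olefin and the E side-chain olefin are kept.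

Step 13
Reactants: 25 tert-butyl (2S)-2-(2-Ar-2-oxoethyl)-6-[(3E)-4-methyl-5-(triethylsilyloxy)pent-3-en-1-yl]-2,3,4,7-tetrahydrooxepine-2-carboxylate
Product: 26 tert-butyl (2S)-2-(2-Ar-2-oxoethyl)-6-[(3E)-5-hydroxy-4-methylpent-3-en-1-yl]-2,3,4,7-tetrahydrooxepine-2-carboxylate
Conditions: PPTS, MeOH/CH2Cl2, 0 °C
Reagents that add atoms: none
Why: Acid-catalysed methanolysis of a primary TES ether is much faster than that of aryl TBS ethers, and the tert-butyl ester and the allylic ring ether are stable to it.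

Step 14
Reactants: 27 (E)-4-hydroxycinnamic acid (p-coumaric acid)
Product: 29 (2E)-3-[4-(tert-butyldimethylsilyloxy)phenyl]prop-2-enoic acid, via silyl ester 28 (not isolated)
Conditions: TBSCl, imidazole, DMF, rt; then AcOH/THF/H2O, rt
Reagents that add atoms: tert-butyldimethylsilyl chloride, CC(C)(C)[Si](C)(C)Cl
Why: Silylation of both acidic hydroxyls followed by selective hydrolysis of the far more labile silyl ester leaves the phenol protected and the E olefin of the natural acid unchanged.

Step 15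
Reactants: 26 tert-butyl (2S)-2-(2-Ar-2-oxoethyl)-6-[(3E)-5-hydroxy-4-methylpent-3-en-1-yl]-2,3,4,7-tetrahydrooxepine-2-carboxylate; 29 (2E)-3-[4-(tert-butyldimethylsilyloxy)phenyl]prop-2-enoic acid
Product: 30 tert-butyl (2S)-2-(2-Ar-2-oxoethyl)-6-[(3E)-5-{[(2E)-3-(4-(tert-butyldimethylsilyloxy)phenyl)prop-2-enoyl]oxy}-4-methylpent-3-en-1-yl]-2,3,4,7-tetrahydrooxepine-2-carboxylate
Conditions: EDC·HCl, DMAP, CH2Cl2, 0 °C to rt
Reagents that add atoms: none
Why: Steglich esterification (carbodiimide activation, DMAP as acyl-transfer catalyst) acylates the only free hydroxyl, the primary allylic alcohol, without allylic transposition or change of either olefin geometry.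

Step 16
Reactants: 30 the tert-butyl ester from step 15
Product: 31 (2S)-2-(2-Ar-2-oxoethyl)-6-[(3E)-5-{[(2E)-3-(4-(tert-butyldimethylsilyloxy)phenyl)prop-2-enoyl]oxy}-4-methylpent-3-en-1-yl]-2,3,4,7-tetrahydrooxepine-2-carboxylic acid
Conditions: TFA/CH2Cl2 1:4, 0 °C
Reagents that add atoms: none
Why: Acidolysis of a tert-butyl ester by the AAL1 pathway (loss of the tert-butyl cation as isobutene) should proceed at 0 °C, where the primary allylic cinnamate and the aryl silyl ethers are expected to survive.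

Step 17
Reactants: 31 the carboxylic acid from step 16
Product: 32 (2S)-2-[2-(2,5-dihydroxyphenyl)-2-oxoethyl]-6-[(3E)-5-{[(2E)-3-(4-hydroxyphenyl)prop-2-enoyl]oxy}-4-methylpent-3-en-1-yl]-2,3,4,7-tetrahydrooxepine-2-carboxylic acid (CNP0602535.2)
Conditions: HF·pyridine, pyridine, THF, 0 °C to rt
Reagents that add atoms: none
Why: Fluoride-mediated desilylation of the three aryl silyl ethers under pyridine-buffered acidic conditions avoids phenoxide formation, so neither the cinnamate ester nor the β-alkoxy ketone (prone to E1cB ring opening under base) is endangered and the (S) centre from step 4 reaches the target unchanged.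

**Compound list**
1 | 2',5'-dihydroxyacetophenone | CC(=O)c1cc(O)ccc1O | starting material
2 | 1-Ar-ethan-1-one | CC(=O)c1cc(O[Si](C)(C)C(C)(C)C)ccc1O[Si](C)(C)C(C)(C)C | intermediate
3 | (1-Ar-ethenyloxy)trimethylsilane | C=C(O[Si](C)(C)C)c1cc(O[Si](C)(C)C(C)(C)C)ccc1O[Si](C)(C)C(C)(C)C | intermediate
4 | 5-bromopent-1-ene | C=CCCCBr | starting material
5 | di-tert-butyl oxalate | CC(C)(C)OC(=O)C(=O)OC(C)(C)C | starting material
6 | pent-4-enylmagnesium bromide | C=CCCC[Mg]Br | intermediate
7 | tert-butyl 2-oxohept-6-enoate | C=CCCCC(=O)C(=O)OC(C)(C)C | intermediate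
8 | tert-butyl (2S)-2-(2-Ar-2-oxoethyl)-2-(trimethylsilyloxy)hept-6-enoate | C=CCCC[C@](CC(=O)c1cc(O[Si](C)(C)C(C)(C)C)ccc1O[Si](C)(C)C(C)(C)C)(C(=O)OC(C)(C)C)O[Si](C)(C)C | intermediate
9 | tert-butyl (2S)-2-(2-Ar-2-oxoethyl)-2-hydroxyhept-6-enoate | C=CCCC[C@](CC(=O)c1cc(O[Si](C)(C)C(C)(C)C)ccc1O[Si](C)(C)C(C)(C)C)(C(=O)OC(C)(C)C)O | intermediate
10 | tert-butyl (2S)-2-(2-Ar-2-oxoethyl)-2,6,7-trihydroxyheptanoate (C6 epimers) | OCC(O)CCC[C@](CC(=O)c1cc(O[Si](C)(C)C(C)(C)C)ccc1O[Si](C)(C)C(C)(C)C)(C(=O)OC(C)(C)C)O | intermediate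
11 | tert-butyl (2S)-2-(2-Ar-2-oxoethyl)-2-hydroxy-6-oxohexanoate | O=CCCC[C@](CC(=O)c1cc(O[Si](C)(C)C(C)(C)C)ccc1O[Si](C)(C)C(C)(C)C)(C(=O)OC(C)(C)C)O | intermediate
12 | tert-butyl (2S)-2-(2-Ar-2-oxoethyl)-6-hydroxyoxane-2-carboxylate (anomers) | OC1CCC[C@](CC(=O)c2cc(O[Si](C)(C)C(C)(C)C)ccc2O[Si](C)(C)C(C)(C)C)(C(=O)OC(C)(C)C)O1 | intermediate
13 | tert-butyl (2S)-2-(2-Ar-2-oxoethyl)-6-(methanesulfonyloxy)oxane-2-carboxylate | CS(=O)(=O)OC1CCC[C@](CC(=O)c2cc(O[Si](C)(C)C(C)(C)C)ccc2O[Si](C)(C)C(C)(C)C)(C(=O)OC(C)(C)C)O1 | intermediate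
14 | tert-butyl (2S)-2-(2-Ar-2-oxoethyl)-3,4-dihydro-2H-pyran-2-carboxylate | C1=CCC[C@](CC(=O)c2cc(O[Si](C)(C)C(C)(C)C)ccc2O[Si](C)(C)C(C)(C)C)(C(=O)OC(C)(C)C)O1 | intermediate
15 | phenylmercury chloride | Cl[Hg]c1ccccc1 | starting material
16 | bromoform | BrC(Br)Br | starting material
17 | phenyl(tribromomethyl)mercury | BrC(Br)(Br)[Hg]c1ccccc1 | intermediate
18 | tert-butyl (3S)-3-(2-Ar-2-oxoethyl)-7,7-dibromo-2-oxabicyclo[4.1.0]heptane-3-carboxylate (both ring-fusion faces) | BrC1(Br)C2CC[C@](CC(=O)c3cc(O[Si](C)(C)C(C)(C)C)ccc3O[Si](C)(C)C(C)(C)C)(C(=O)OC(C)(C)C)OC12 | intermediate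
19 | tert-butyl (2S)-2-(2-Ar-2-oxoethyl)-6-bromo-7-methoxy-2,3,4,7-tetrahydrooxepine-2-carboxylate (C7 epimers) | BrC1=CCC[C@](CC(=O)c2cc(O[Si](C)(C)C(C)(C)C)ccc2O[Si](C)(C)C(C)(C)C)(C(=O)OC(C)(C)C)OC1OC | intermediate
20 | tert-butyl (2S)-2-(2-Ar-2-oxoethyl)-6-bromo-2,3,4,7-tetrahydrooxepine-2-carboxylate | BrC1=CCC[C@](CC(=O)c2cc(O[Si](C)(C)C(C)(C)C)ccc2O[Si](C)(C)C(C)(C)C)(C(=O)OC(C)(C)C)OC1 | intermediate
21 | 5-bromo-2-methylpent-2-ene | CC(C)=CCCBr | starting material
22 | (2E)-5-bromo-2-methylpent-2-en-1-ol | C/C(=C\CCBr)CO | intermediate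
23 | [(2E)-5-bromo-2-methylpent-2-en-1-yl]oxy(triethyl)silane | C/C(=C\CCBr)CO[Si](CC)(CC)CC | intermediate
24 | [(3E)-4-methyl-5-(triethylsilyloxy)pent-3-en-1-yl]zinc bromide | C/C(=C\CC[Zn]Br)CO[Si](CC)(CC)CC | intermediate
25 | tert-butyl (2S)-2-(2-Ar-2-oxoethyl)-6-[(3E)-4-methyl-5-(triethylsilyloxy)pent-3-en-1-yl]-2,3,4,7-tetrahydrooxepine-2-carboxylate | C/C(=C\CCC1=CCC[C@](CC(=O)c2cc(O[Si](C)(C)C(C)(C)C)ccc2O[Si](C)(C)C(C)(C)C)(C(=O)OC(C)(C)C)OC1)CO[Si](CC)(CC)CC | intermediate
26 | tert-butyl (2S)-2-(2-Ar-2-oxoethyl)-6-[(3E)-5-hydroxy-4-methylpent-3-en-1-yl]-2,3,4,7-tetrahydrooxepine-2-carboxylate | C/C(=C\CCC1=CCC[C@](CC(=O)c2cc(O[Si](C)(C)C(C)(C)C)ccc2O[Si](C)(C)C(C)(C)C)(C(=O)OC(C)(C)C)OC1)CO | intermediate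
27 | (E)-4-hydroxycinnamic acid | O=C(O)/C=C/c1ccc(O)cc1 | starting material
28 | tert-butyldimethylsilyl (2E)-3-[4-(tert-butyldimethylsilyloxy)phenyl]prop-2-enoate | CC(C)(C)[Si](C)(C)OC(=O)/C=C/c1ccc(O[Si](C)(C)C(C)(C)C)cc1 | intermediate
29 | (2E)-3-[4-(tert-butyldimethylsilyloxy)phenyl]prop-2-enoic acid | O=C(O)/C=C/c1ccc(O[Si](C)(C)C(C)(C)C)cc1 | intermediate
30 | tert-butyl (2S)-2-(2-Ar-2-oxoethyl)-6-[(3E)-5-{[(2E)-3-(4-(tert-butyldimethylsilyloxy)phenyl)prop-2-enoyl]oxy}-4-methylpent-3-en-1-yl]-2,3,4,7-tetrahydrooxepine-2-carboxylate | C/C(=C\CCC1=CCC[C@](CC(=O)c2cc(O[Si](C)(C)C(C)(C)C)ccc2O[Si](C)(C)C(C)(C)C)(C(=O)OC(C)(C)C)OC1)COC(=O)/C=C/c1ccc(O[Si](C)(C)C(C)(C)C)cc1 | intermediate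
31 | (2S)-2-(2-Ar-2-oxoethyl)-6-[(3E)-5-{[(2E)-3-(4-(tert-butyldimethylsilyloxy)phenyl)prop-2-enoyl]oxy}-4-methylpent-3-en-1-yl]-2,3,4,7-tetrahydrooxepine-2-carboxylic acid | C/C(=C\CCC1=CCC[C@](CC(=O)c2cc(O[Si](C)(C)C(C)(C)C)ccc2O[Si](C)(C)C(C)(C)C)(C(=O)O)OC1)COC(=O)/C=C/c1ccc(O[Si](C)(C)C(C)(C)C)cc1 | intermediate
32 | (2S)-2-[2-(2,5-dihydroxyphenyl)-2-oxoethyl]-6-[(3E)-5-{[(2E)-3-(4-hydroxyphenyl)prop-2-enoyl]oxy}-4-methylpent-3-en-1-yl]-2,3,4,7-tetrahydrooxepine-2-carboxylic acid | C/C(=C\CCC1=CCC[C@](CC(=O)c2cc(O)ccc2O)(C(=O)O)OC1)COC(=O)/C=C/c1ccc(O)cc1 | target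

**Step count and risks**
Total steps: 17. Longest linear sequence: 12 steps (1, 2, 4, 5, 6, 8, 9, 12, 13, 15, 16, 17, from 2',5'-dihydroxyacetophenone).

Step 8. What may go wrong: carbene transfer from 17 needs about 80 °C, and at that temperature the oxygen-activated dibromocyclopropane may ionise before methanol is present and shed HBr to a bromodienyl ether. A low-temperature, base-generated carbene is not open to 14, because deprotonation next to the aryl ketone would expel the enol-ether oxygen by β-elimination. The fallback sets out from 14 and comes back at 19; it takes the ketone out of play for the ring expansion. NaBH4 in MeOH at 0 °C should reduce 14 to tert-butyl (2S)-2-(2-Ar-2-hydroxyethyl)-3,4-dihydro-2H-pyran-2-carboxylate F1 (carbinol epimers). TESCl and imidazole should then give tert-butyl (2S)-2-[2-Ar-2-(triethylsilyloxy)ethyl]-3,4-dihydro-2H-pyran-2-carboxylate F2. With no enolisable ketone, dibromocarbene can be made from bromoform 16 and KOtBu in pentane at −20 °C, where the adduct tert-butyl (3S)-3-[2-Ar-2-(triethylsilyloxy)ethyl]-7,7-dibromo-2-oxabicyclo[4.1.0]heptane-3-carboxylate F3 should persist. AgClO4 and NaHCO3 in MeOH at 0 °C should open it to tert-butyl (2S)-2-[2-Ar-2-(triethylsilyloxy)ethyl]-6-bromo-7-methoxy-2,3,4,7-tetrahydrooxepine-2-carboxylate F4. PPTS in MeOH frees tert-butyl (2S)-2-(2-Ar-2-hydroxyethyl)-6-bromo-7-methoxy-2,3,4,7-tetrahydrooxepine-2-carboxylate F5, and Dess–Martin periodinane in CH2Cl2 restores the ketone, which is 19.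

Step 9. What may go wrong: the bromine on C6 retards ionisation at C7, so the Lewis acid may instead strip the tert-butyl group (directly or after the ester carbonyl has captured the C7 cation), and the silane may reduce the activated aryl ketone. The fallback sets out from 19 and comes back at 25; it inverts the order of coupling and reduction so that the cation to be reduced carries an alkyl group on C6 and forms under far milder acid. Negishi coupling of 19 with alkylzinc bromide 24 under the conditions of step 12 should give tert-butyl (2S)-2-(2-Ar-2-oxoethyl)-7-methoxy-6-[(3E)-4-methyl-5-(triethylsilyloxy)pent-3-en-1-yl]-2,3,4,7-tetrahydrooxepine-2-carboxylate F6. Et3SiH with catalytic TMSOTf in CH2Cl2 at −78 °C should then reduce the acetal to 25.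

Step 4. What may go wrong: the ortho silyloxy group twists and encumbers the aryl enol silane, so turnover may stall or facial selectivity may erode, and C2 would be formed with insufficient enantiomeric purity. The fallback sets out from 7 and comes back at 8; it moves the aryl group out of the stereo-determining step. S-Ethyl thioacetate with LDA and TMSCl gives 1-(ethylsulfanyl)-1-(trimethylsilyloxy)ethene F7, an unhindered silyl ketene thioacetal of the class that performs best in this copper-catalysed aldol. With 7, Cu(OTf)2 and (S,S)-tBu-box in THF at −78 °C it should give tert-butyl (2S)-2-[2-(ethylsulfanyl)-2-oxoethyl]-2-(trimethylsilyloxy)hept-6-enoate F8, isolated without acid treatment. Separately, bromohydroquinone is silylated (TBSCl, imidazole) to 2-bromo-1,4-bis(tert-butyldimethylsilyloxy)benzene F9. Mg in THF converts it into [2,5-bis(tert-butyldimethylsilyloxy)phenyl]magnesium bromide F10, and ZnBr2 into [2,5-bis(tert-butyldimethylsilyloxy)phenyl]zinc bromide F11. Fukuyama coupling of F8 with F11 (PdCl2(PPh3)2, THF/toluene, rt) should give the aryl ketone 8, which the acid treatment of step 4 turns into 9.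

**Further compounds**
F1 | step 8 | tert-butyl (2S)-2-(2-Ar-2-hydroxyethyl)-3,4-dihydro-2H-pyran-2-carboxylate | C1=CCC[C@](CC(O)c2cc(O[Si](C)(C)C(C)(C)C)ccc2O[Si](C)(C)C(C)(C)C)(C(=O)OC(C)(C)C)O1
F2 | step 8 | tert-butyl (2S)-2-[2-Ar-2-(triethylsilyloxy)ethyl]-3,4-dihydro-2H-pyran-2-carboxylate | C1=CCC[C@](CC(O[Si](CC)(CC)CC)c2cc(O[Si](C)(C)C(C)(C)C)ccc2O[Si](C)(C)C(C)(C)C)(C(=O)OC(C)(C)C)O1
F3 | step 8 | tert-butyl (3S)-3-[2-Ar-2-(triethylsilyloxy)ethyl]-7,7-dibromo-2-oxabicyclo[4.1.0]heptane-3-carboxylate | BrC1(Br)C2CC[C@](CC(O[Si](CC)(CC)CC)c3cc(O[Si](C)(C)C(C)(C)C)ccc3O[Si](C)(C)C(C)(C)C)(C(=O)OC(C)(C)C)OC12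
F4 | step 8 | tert-butyl (2S)-2-[2-Ar-2-(triethylsilyloxy)ethyl]-6-bromo-7-methoxy-2,3,4,7-tetrahydrooxepine-2-carboxylate | BrC1=CCC[C@](CC(O[Si](CC)(CC)CC)c2cc(O[Si](C)(C)C(C)(C)C)ccc2O[Si](C)(C)C(C)(C)C)(C(=O)OC(C)(C)C)OC1OC
F5 | step 8 | tert-butyl (2S)-2-(2-Ar-2-hydroxyethyl)-6-bromo-7-methoxy-2,3,4,7-tetrahydrooxepine-2-carboxylate | BrC1=CCC[C@](CC(O)c2cc(O[Si](C)(C)C(C)(C)C)ccc2O[Si](C)(C)C(C)(C)C)(C(=O)OC(C)(C)C)OC1OC
F6 | step 9 | tert-butyl (2S)-2-(2-Ar-2-oxoethyl)-7-methoxy-6-[(3E)-4-methyl-5-(triethylsilyloxy)pent-3-en-1-yl]-2,3,4,7-tetrahydrooxepine-2-carboxylate | C/C(=C\CCC1=CCC[C@](CC(=O)c2cc(O[Si](C)(C)C(C)(C)C)ccc2O[Si](C)(C)C(C)(C)C)(C(=O)OC(C)(C)C)OC1OC)CO[Si](CC)(CC)CC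
F7 | step 4 | 1-(ethylsulfanyl)-1-(trimethylsilyloxy)ethene | C=C(SCC)O[Si](C)(C)C
F8 | step 4 | tert-butyl (2S)-2-[2-(ethylsulfanyl)-2-oxoethyl]-2-(trimethylsilyloxy)hept-6-enoate | C=CCCC[C@](CC(=O)SCC)(C(=O)OC(C)(C)C)O[Si](C)(C)C
F9 | step 4 | 2-bromo-1,4-bis(tert-butyldimethylsilyloxy)benzene | Brc1cc(O[Si](C)(C)C(C)(C)C)ccc1O[Si](C)(C)C(C)(C)C
F10 | step 4 | [2,5-bis(tert-butyldimethylsilyloxy)phenyl]magnesium bromide | Br[Mg]c1cc(O[Si](C)(C)C(C)(C)C)ccc1O[Si](C)(C)C(C)(C)C
F11 | step 4 | [2,5-bis(tert-butyldimethylsilyloxy)phenyl]zinc bromide | Br[Zn]c1cc(O[Si](C)(C)C(C)(C)C)ccc1O[Si](C)(C)C(C)(C)C
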